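Readings and results were generated by integration from invented constants, and the scatter is random.

The reagent is what this kinetic resolution spends, and the question is how much of it stands in the flask when the rate is asked for.

| flask | left-handed substrate | right-handed substrate | reagent | precatalyst | remark |
|---|---|---|---|---|---|
| epsilon | 0.10 M | 0.10 M | 0.11 M | 0.50 mM | run made earlier |
| delta | 0.10 M | 0.10 M | 0.11 M | 0.75 mM | run made earlier |
| flask | 0.10 M | 0.10 M | 0.110 M | 1.0 mM |  |

| run | time / min | left-handed product / % |
|---|---|---|
| epsilon | 2.50 | 1.1 |
| epsilon | 4.00 | 3.5 |
| epsilon | 8.00 | 6.6 |
| epsilon | 12.0 | 8.8 |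
| epsilon | 20.0 | 13.4 |
| epsilon | 30.0 | 16.8 |
| delta | 5.00 | 5.7 |
| delta | 10.0 | 11.4 |
| delta | 15.0 | 15.9 |
| delta | 20.0 | 18.8 |
| delta | 25.0 | 20.2 |
| delta | 30.0 | 22.2 |

(each reading ± 0.5 percentage points)

- free catalyst is single-handed; left-handed substrate and right-handed substrate are mirror images of each other, charged as a racemate, each of them at the stated concentration
- what was read earlier has a scatter of 0.5 percentage points, one standard deviation
- no earlier run changes the charge of reagent; that part of a forecast is a guess

- factor on the rate of making left-handed product when 30 % of the left-handed substrate and right-handed substrate together are converted if reagent is charged twice over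
- factor on the rate when 30 % of the left-handed substrate and right-handed substrate together are converted if precatalyst is charged at 10 mM instead

Take the main step first: active catalyst turns left-handed substrate and reagent into left-handed product, one reagent per product. Comparisons at equal conversion hold the substrate fixed, so the rate follows active catalyst times reagent. Conversion itself consumes 0.0600 M of reagent, and the reagent margin, the charge less that amount, is 0.0500 M. Then:

doubled reagent: 3.20
tenfold precatalyst: 10.0

Next comes the wait for active catalyst, seen in the epsilon run's slow start. It pulls the second factor down where conversion arrives early.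

Last comes a drain on reagent running by the clock, one reading of the drift between the runs. It subtracts from the margin. The readings give it no size, so this reckoning assumes 0.0250 M, half of the margin, in the flask and in the doubled-reagent flask, and none in the flask at 10 mM:

doubled reagent: 5.40
tenfold precatalyst: 20.0

The forecast gives 1.5 and 18, on its own grounds: “points to catalyst dying with clock time”. The two part on the first factor, 5.40 here against 1.5, and the forecast places the loss in the catalyst, not the reagent.

The flask gives 6.19 and 66.2.

    free catalyst + left-handed substrate ⇌ catalyst intermediate A (K = 30.0 M⁻¹, k = 4.40 M⁻¹ s⁻¹)
    free catalyst + right-handed substrate ⇌ catalyst intermediate B (K = 2.80 M⁻¹, k = 12.0 M⁻¹ s⁻¹)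
    reagent + catalyst intermediate A → free catalyst + left-handed product (k = 1.60 M⁻¹ s⁻¹)
    reagent + catalyst intermediate B → free catalyst + right-handed product (k = 0.0790 M⁻¹ s⁻¹)
    precatalyst → free catalyst (k = 0.0130 s⁻¹)
    2 reagent → self-condensation product (k = 0.00560 M⁻¹ s⁻¹)

In the 1.0 mM flask, half of the self-condensation turnover up to 40.0 min is done by 3.95 min, earlier than the same mark for left-handed product at 9.54 min. By 40.0 min the 0.0228 M of self-condensation product in that flask holds 0.0455 M of reagent, nearly all of the margin of 0.0500 M. The flask charged at 10 mM has the same margin on paper, and its factor of 66.2 stands 6.62 times above its tenfold catalyst.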